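**Plan**

- Retrosynthesis, with the ring numbered as in the target (C1 acyl, C2 stilbenyl-aryl, C3 =CH, C4 C–Me, C5 CH2, C6 dihydroxyphenyl): six phenols are masked as aryl esters, a Me3Si group is put back on C3 with the alkene moved to C4=C5 (allylsilane retron), and the cyclohexene is cut at C2–C3 and C1–C6 by a [4+2] disconnection.
- Enabling feature: C1–C2 with its trans acyl/aryl pair is a former E-enone whose 2-hydroxyaryl ketone can chelate boron. C6–C5–C4(Me)–C3 is a 1-aryl-3-methylbutadiene unit one allylic shift away from the ring alkene, and a silyl group on the diene terminus C3 makes that shift exact.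
- Fragments: chalcone 6 (Heck, Claisen–Schmidt, selective acetylation) and silyl diene 12 (pivaloylation, Takai, hydroboration/Suzuki–Miyaura), three steps each.
- Forward: step 7 closes the cyclohexene from 6 and 12, step 8 moves the alkene to C3=C4 by protodesilylation, step 9 frees the six esterified phenols.
- Stereochemistry: C1/C2 trans from the E-enone; C6 from the exo-acyl/endo-aryl approach of the E,E-diene; absolute configuration from a chiral borate; the silyl-bearing centre is erased in step 8.

Key step: step 7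

Assumption: the borate of 6 built on one enantiomer of the biaryl diol is taken to screen the Si face of the enone α-carbon (spiro-borate model, s-cis enone), so that 12 adds to the Re face; which enantiomer does so is to be established on the first run.

**Route**

Step 1
Reactants: 1 2-hydroxy-5-iodobenzaldehyde; 2 5-ethenyl-1,3-phenylene diacetate (3,5-diacetoxystyrene)
Product: 3 5-[(E)-2-(3-formyl-4-hydroxyphenyl)ethenyl]-1,3-phenylene diacetate
Conditions: Pd(OAc)2 (3 mol %), P(o-tol)3 (6 mol %), Et3N (1.5 equiv), MeCN, 80 °C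
Reagents that add atoms: none
Why: Heck reaction, in which oxidative addition of the aryl iodide to zerovalent palladium, syn-insertion of the styrene and syn-β-hydride elimination should give the E-stilbene, the acetyl groups staying on the less acidic resorcinol oxygens.

Step 2
Reactants: 3 5-[(E)-2-(3-formyl-4-hydroxyphenyl)ethenyl]-1,3-phenylene diacetate; 4 1-(2,4-dihydroxyphenyl)ethan-1-one
Product: 5 (E)-1-(2,4-dihydroxyphenyl)-3-{5-[(E)-2-(3,5-dihydroxyphenyl)ethenyl]-2-hydroxyphenyl}prop-2-en-1-one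
Conditions: KOH (50% aq., 15 equiv), EtOH, 0 °C → rt, argon; then 1 M HCl to pH 5, 0 °C
Reagents that add atoms: none
Why: Claisen–Schmidt condensation (aldol addition, then E1cB dehydration) should give the thermodynamically preferred E-enone, while hydroxide cleaves the two aryl acetates in the same pot.

Step 3
Reactants: 5 (E)-1-(2,4-dihydroxyphenyl)-3-{5-[(E)-2-(3,5-dihydroxyphenyl)ethenyl]-2-hydroxyphenyl}prop-2-en-1-one
Product: 6 (E)-1-(4-acetoxy-2-hydroxyphenyl)-3-{2-acetoxy-5-[(E)-2-(3,5-diacetoxyphenyl)ethenyl]phenyl}prop-2-en-1-one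
Conditions: Ac2O (4.2 equiv), pyridine, CH2Cl2, −10 → 0 °C
Reagents that add atoms: acetic anhydride, CC(=O)OC(C)=O
Why: O-acylation of the four non-chelated phenols; the hydroxyl ortho to the ketone is held in a hydrogen bond to the carbonyl oxygen and should stay free for boron binding in step 7.

Step 4
Reactants: 7 2,4-dihydroxybenzaldehyde
Product: 8 4-formyl-1,3-phenylene bis(2,2-dimethylpropanoate)
Conditions: t-BuCOCl (2.4 equiv), Et3N (3 equiv), DMAP (0.1 equiv), CH2Cl2, 0 °C → rt
Reagents that add atoms: pivaloyl chloride, CC(C)(C)C(=O)Cl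
Why: DMAP-catalysed O-acylation; pivalates are chosen because they should survive the chromium reagent of step 5 and the aqueous phosphate of step 6 and still fall to methanolysis in step 9.

Step 5
Reactants: 8 4-formyl-1,3-phenylene bis(2,2-dimethylpropanoate)
Product: 9 4-[(E)-2-iodoethenyl]-1,3-phenylene bis(2,2-dimethylpropanoate)
Conditions: CHI3 (2 equiv), CrCl2 (6 equiv), THF/1,4-dioxane, 0 °C → rt
Reagents that add atoms: iodoform, IC(I)I
Why: Takai olefination, in which the geminal dichromium species formed from iodoform and divalent chromium adds to the aldehyde and anti-elimination should give the E-vinyl iodide, aryl esters being inert to the reagent.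

Step 6
Reactants: 10 trimethyl(prop-1-yn-1-yl)silane; 9 4-[(E)-2-iodoethenyl]-1,3-phenylene bis(2,2-dimethylpropanoate)
Product: 12 4-[(1E,3E)-3-methyl-4-(trimethylsilyl)buta-1,3-dien-1-yl]-1,3-phenylene bis(2,2-dimethylpropanoate), via vinylborane 11 (not isolated)
Conditions: 9-borabicyclo[3.3.1]nonane (9-BBN, 1.05 equiv), THF, 0 °C → rt; then 9, PdCl2(dppf) (5 mol %), K3PO4 (3 M aq., 3 equiv), DMF, rt
Reagents that add atoms: none
Why: syn-hydroboration with the bulky borane should place boron on the methyl-bearing alkyne carbon (away from silicon), and the Suzuki–Miyaura coupling proceeds with retention at both alkenyl carbons, so the silyl group ends trans to the new C–C bond and the diene is E,E.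

Step 7
Reactants: 6 (E)-1-(4-acetoxy-2-hydroxyphenyl)-3-{2-acetoxy-5-[(E)-2-(3,5-diacetoxyphenyl)ethenyl]phenyl}prop-2-en-1-one; 12 4-[(1E,3E)-3-methyl-4-(trimethylsilyl)buta-1,3-dien-1-yl]-1,3-phenylene bis(2,2-dimethylpropanoate) (1.5 equiv)
Product: 13 (4-acetoxy-2-hydroxyphenyl){(1R,2S,5S,6R)-6-{2-acetoxy-5-[(E)-2-(3,5-diacetoxyphenyl)ethenyl]phenyl}-2-[2,4-bis(pivaloyloxy)phenyl]-4-methyl-5-(trimethylsilyl)cyclohex-3-en-1-yl}methanone
Conditions: B(OPh)3 (0.3 equiv), 3,3'-dibromo-1,1'-bi-2-naphthol (0.3 equiv) as the enantiomer that leads to 13, 4 Å molecular sieves, PhCF3, 40 °C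
Reagents that add atoms: none
Why: The phenol and ketone oxygens of 6 chelate boron in a six-membered borate ring that also carries the biaryl diolate, which lowers the enone LUMO and screens one face, and the s-cis diene 12 then adds in a concerted, asynchronous, suprafacial [4+2] cycloaddition (Diels–Alder reaction), the closest known reaction type being the chiral-borate-promoted cycloaddition of 2'-hydroxychalcones with 1-aryl-3-methylbuta-1,3-dienes. The cyclohexene ring is closed intermolecularly in the [4π+2π] mode through a boat-like transition state, forming C1–C2 and C5–C6 of the adduct (C1–C6 and C2–C3 in target numbering) on the same face of each component. C1 and C6 are trans because the E-enone geometry is conserved, C2 is set relative to C1 by the transition state that places the borate-bearing acyl group exo and the β-aryl group endo to the E,E-diene, C5 (silyl) follows from the E-vinylsilane terminus and is erased in step 8, and the absolute configuration follows from addition to the Cα-Re/Cβ-Re face left open by the ligand. The step needs regioselectivity (aryl terminus of the diene to Cα, silyl terminus to Cβ), which the largest HOMO coefficient at the silyl-bearing terminus (reinforced by the 1-aryl and 3-methyl groups) and the largest LUMO coefficient at Cβ should secure; exo selectivity, which the bulk of the spiro-borate on the acyl side should favour; and facial selectivity, which rests on the ligand.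

Step 8
Reactants: 13 (4-acetoxy-2-hydroxyphenyl){(1R,2S,5S,6R)-6-{2-acetoxy-5-[(E)-2-(3,5-diacetoxyphenyl)ethenyl]phenyl}-2-[2,4-bis(pivaloyloxy)phenyl]-4-methyl-5-(trimethylsilyl)cyclohex-3-en-1-yl}methanone
Product: 14 (4-acetoxy-2-hydroxyphenyl){(1R,2R,6S)-2-{2-acetoxy-5-[(E)-2-(3,5-diacetoxyphenyl)ethenyl]phenyl}-6-[2,4-bis(pivaloyloxy)phenyl]-4-methylcyclohex-3-en-1-yl}methanone
Conditions: CF3CO2H (5 equiv), CH2Cl2, 0 °C; then aq. NaHCO3
Reagents that add atoms: none
Why: Protodesilylation of an allylsilane (SE2'), in which protonation at the alkene carbon remote from silicon gives a tertiary β-silyl cation and loss of the silyl group should place the double bond between the methyl-bearing carbon and the former silyl carbon, erasing that stereocentre and leaving the other three untouched (the descriptors change only through renumbering).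

Step 9
Reactants: 14 (4-acetoxy-2-hydroxyphenyl){(1R,2R,6S)-2-{2-acetoxy-5-[(E)-2-(3,5-diacetoxyphenyl)ethenyl]phenyl}-6-[2,4-bis(pivaloyloxy)phenyl]-4-methylcyclohex-3-en-1-yl}methanone
Product: 15 (2,4-dihydroxyphenyl){(1R,2R,6S)-6-(2,4-dihydroxyphenyl)-2-{5-[(E)-2-(3,5-dihydroxyphenyl)ethenyl]-2-hydroxyphenyl}-4-methylcyclohex-3-en-1-yl}methanone
Conditions: K2CO3 (3 equiv), degassed MeOH/THF, 0 °C → rt, argon; then AcOH to pH 6
Reagents that add atoms: none
Why: Base-mediated transesterification (methanolysis) of the four acetates and two pivalates; the all-trans ring with three equatorial substituents is the thermodynamic arrangement, so the centre α to the ketone should not be eroded.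

**Compound list**

1 | 2-hydroxy-5-iodobenzaldehyde | O=Cc1cc(I)ccc1O | starting material
2 | 5-ethenyl-1,3-phenylene diacetate | C=Cc1cc(OC(C)=O)cc(OC(C)=O)c1 | starting material
3 | 5-[(E)-2-(3-formyl-4-hydroxyphenyl)ethenyl]-1,3-phenylene diacetate | O=Cc1cc(/C=C/c2cc(OC(C)=O)cc(OC(C)=O)c2)ccc1O | intermediate
4 | 1-(2,4-dihydroxyphenyl)ethan-1-one | CC(=O)c1ccc(O)cc1O | starting material
5 | (E)-1-(2,4-dihydroxyphenyl)-3-{5-[(E)-2-(3,5-dihydroxyphenyl)ethenyl]-2-hydroxyphenyl}prop-2-en-1-one | O=C(/C=C/c1cc(/C=C/c2cc(O)cc(O)c2)ccc1O)c1ccc(O)cc1O | intermediate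
6 | (E)-1-(4-acetoxy-2-hydroxyphenyl)-3-{2-acetoxy-5-[(E)-2-(3,5-diacetoxyphenyl)ethenyl]phenyl}prop-2-en-1-one | O=C(/C=C/c1cc(/C=C/c2cc(OC(C)=O)cc(OC(C)=O)c2)ccc1OC(C)=O)c1ccc(OC(C)=O)cc1O | intermediate
7 | 2,4-dihydroxybenzaldehyde | O=Cc1ccc(O)cc1O | starting material
8 | 4-formyl-1,3-phenylene bis(2,2-dimethylpropanoate) | O=Cc1ccc(OC(=O)C(C)(C)C)cc1OC(=O)C(C)(C)C | intermediate
9 | 4-[(E)-2-iodoethenyl]-1,3-phenylene bis(2,2-dimethylpropanoate) | I/C=C/c1ccc(OC(=O)C(C)(C)C)cc1OC(=O)C(C)(C)C | intermediate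
10 | trimethyl(prop-1-yn-1-yl)silane | CC#C[Si](C)(C)C | starting material
11 | (Z)-[2-(9-borabicyclo[3.3.1]nonan-9-yl)prop-1-en-1-yl]trimethylsilane (silicon cis to methyl) | C[Si](C)(C)/C=C(\C)B1C2CCCC1CCC2 | intermediate
12 | 4-[(1E,3E)-3-methyl-4-(trimethylsilyl)buta-1,3-dien-1-yl]-1,3-phenylene bis(2,2-dimethylpropanoate) | C[Si](C)(C)/C=C(\C)/C=C/c1ccc(OC(=O)C(C)(C)C)cc1OC(=O)C(C)(C)C | intermediate
13 | (4-acetoxy-2-hydroxyphenyl){(1R,2S,5S,6R)-6-{2-acetoxy-5-[(E)-2-(3,5-diacetoxyphenyl)ethenyl]phenyl}-2-[2,4-bis(pivaloyloxy)phenyl]-4-methyl-5-(trimethylsilyl)cyclohex-3-en-1-yl}methanone | CC1=C[C@H](c2ccc(OC(=O)C(C)(C)C)cc2OC(=O)C(C)(C)C)[C@@H](C(=O)c2ccc(OC(C)=O)cc2O)[C@H](c2cc(/C=C/c3cc(OC(C)=O)cc(OC(C)=O)c3)ccc2OC(C)=O)[C@@H]1[Si](C)(C)C | intermediate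
14 | (4-acetoxy-2-hydroxyphenyl){(1R,2R,6S)-2-{2-acetoxy-5-[(E)-2-(3,5-diacetoxyphenyl)ethenyl]phenyl}-6-[2,4-bis(pivaloyloxy)phenyl]-4-methylcyclohex-3-en-1-yl}methanone | CC1=C[C@@H](c2cc(/C=C/c3cc(OC(C)=O)cc(OC(C)=O)c3)ccc2OC(C)=O)[C@H](C(=O)c2ccc(OC(C)=O)cc2O)[C@@H](c2ccc(OC(=O)C(C)(C)C)cc2OC(=O)C(C)(C)C)C1 | intermediate
15 | (2,4-dihydroxyphenyl){(1R,2R,6S)-6-(2,4-dihydroxyphenyl)-2-{5-[(E)-2-(3,5-dihydroxyphenyl)ethenyl]-2-hydroxyphenyl}-4-methylcyclohex-3-en-1-yl}methanone | CC1=C[C@@H](c2cc(/C=C/c3cc(O)cc(O)c3)ccc2O)[C@H](C(=O)c2ccc(O)cc2O)[C@@H](c2ccc(O)cc2O)C1 | target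

**Step count and risks**

Total steps: 9. Longest linear sequence: 6 (steps 1, 2, 3, 7, 8, 9; the diene arm 4, 5, 6, 7, 8, 9 is equally long).

Steps most likely to fail:

1. Step 7. The doubly end-substituted diene may add slowly, and the borate may discriminate poorly between the two enone faces or between the exo-acyl and endo-acyl approaches. The fallback gives up catalyst control. It sets out from 6 and 12, which are heated without promoter (toluene, 2,6-di-tert-butyl-4-methylphenol, sealed tube, 150 °C) in a thermal Diels–Alder reaction of the kind known for 2'-hydroxychalcones and aryl dienes. The exo adduct is separated from the endo isomer on silica as the racemate, that is 13 together with its enantiomer (4-acetoxy-2-hydroxyphenyl){(1S,2R,5R,6S)-6-{2-acetoxy-5-[(E)-2-(3,5-diacetoxyphenyl)ethenyl]phenyl}-2-[2,4-bis(pivaloyloxy)phenyl]-4-methyl-5-(trimethylsilyl)cyclohex-3-en-1-yl}methanone F1. The enantiomers are resolved by preparative HPLC on a cellulose tris(3,5-dimethylphenylcarbamate) phase, and the route is rejoined at 13.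

2. Step 6. Hydroboration may deliver boron to the silicon-bearing carbon or run on to double hydroboration, and the aqueous base of the coupling may strip pivaloyl groups. The fallback builds the diene by olefination from a vinylsilane of fixed geometry; it sets out from 8 and comes back at 12. Commercial 3-(trimethylsilyl)prop-2-yn-1-ol undergoes copper-catalysed anti-carbomagnesiation (MeMgBr, CuI 10 mol %, THF, −10 °C → rt; the alkoxide directs magnesium to the silyl carbon, so methyl and silicon end cis) to (E)-2-methyl-3-(trimethylsilyl)prop-2-en-1-ol F2. PBr3 (Et2O, 0 °C) gives [(E)-3-bromo-2-methylprop-1-en-1-yl]trimethylsilane F3, and a Michaelis–Arbuzov reaction with P(OEt)3 (120 °C) gives diethyl [(E)-2-methyl-3-(trimethylsilyl)prop-2-en-1-yl]phosphonate F4. Horner–Wadsworth–Emmons olefination of aldehyde 8 (LiN(SiMe3)2, THF, −78 → 0 °C) should then give the E,E-diene 12.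

3. Step 2. Condensation of the polyphenoxide partners may stall, and the electron-rich stilbene phenoxide may degrade oxidatively in strong base. The fallback forms the enone under neutral conditions by Wittig olefination; it sets out from 3 and comes back at 6. Commercial 2-chloro-1-(2,4-dihydroxyphenyl)ethan-1-one and PPh3 (MeCN, 60 °C) give [2-(2,4-dihydroxyphenyl)-2-oxoethyl]triphenylphosphonium chloride F5, and NaOH (1.0 equiv, H2O/CH2Cl2) gives the stabilised ylide 1-(2,4-dihydroxyphenyl)-2-(triphenyl-λ5-phosphanylidene)ethan-1-one F6. With aldehyde 3 (toluene, 90 °C) this should give the E-enone 5-[(E)-2-{3-[(E)-3-(2,4-dihydroxyphenyl)-3-oxoprop-1-en-1-yl]-4-hydroxyphenyl}ethenyl]-1,3-phenylene diacetate F7. Ac2O (2.1 equiv)/pyridine at 0 °C then acylates its two non-chelated phenols to give 6.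

**Further compounds**

F1 | step 7 | (4-acetoxy-2-hydroxyphenyl){(1S,2R,5R,6S)-6-{2-acetoxy-5-[(E)-2-(3,5-diacetoxyphenyl)ethenyl]phenyl}-2-[2,4-bis(pivaloyloxy)phenyl]-4-methyl-5-(trimethylsilyl)cyclohex-3-en-1-yl}methanone | CC1=C[C@@H](c2ccc(OC(=O)C(C)(C)C)cc2OC(=O)C(C)(C)C)[C@H](C(=O)c2ccc(OC(C)=O)cc2O)[C@@H](c2cc(/C=C/c3cc(OC(C)=O)cc(OC(C)=O)c3)ccc2OC(C)=O)[C@H]1[Si](C)(C)C
F2 | step 6 | (E)-2-methyl-3-(trimethylsilyl)prop-2-en-1-ol | C[Si](C)(C)/C=C(\C)CO
F3 | step 6 | [(E)-3-bromo-2-methylprop-1-en-1-yl]trimethylsilane | C[Si](C)(C)/C=C(\C)CBr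
F4 | step 6 | diethyl [(E)-2-methyl-3-(trimethylsilyl)prop-2-en-1-yl]phosphonate | CCOP(=O)(C/C(C)=C/[Si](C)(C)C)OCC
F5 | step 2 | [2-(2,4-dihydroxyphenyl)-2-oxoethyl]triphenylphosphonium chloride | O=C(C[P+](c1ccccc1)(c1ccccc1)c1ccccc1)c1ccc(O)cc1O.[Cl-]
F6 | step 2 | 1-(2,4-dihydroxyphenyl)-2-(triphenyl-λ5-phosphanylidene)ethan-1-one | O=C(C=P(c1ccccc1)(c1ccccc1)c1ccccc1)c1ccc(O)cc1O
F7 | step 2 | 5-[(E)-2-{3-[(E)-3-(2,4-dihydroxyphenyl)-3-oxoprop-1-en-1-yl]-4-hydroxyphenyl}ethenyl]-1,3-phenylene diacetate | O=C(/C=C/c1cc(/C=C/c2cc(OC(C)=O)cc(OC(C)=O)c2)ccc1O)c1ccc(O)cc1O
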